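The exocyclic C–C bond between the aryloxy-bearing CH2 and C2 of the oxolane ring is made at the ketone oxidation level. C2 carries the ring oxygen, so it can enter as the acyl carbon of an open-chain thioester in which C3 (from (R)-citramalic acid) and C5 (CBS reduction) are already set; the CH2 enters as the α-oxygenated tin reagent made from isofraxidin. A palladium/copper thioester–stannane ketone synthesis joins the two halves under neutral conditions that spare the coumarin; desilylation in the same flask lets the C5 hydroxyl close onto C2 to give the ring as a hemiketal. Silane reduction of the derived oxocarbenium ion then fixes C2.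

Key step: step 7

Assumption: isofraxidin, (R)-citramalic acid, tributyl(iodomethyl)stannane and 2-methylprop-1-enylmagnesium bromide solution are taken as purchasable; hemiketal 11 is handled as a mixture of C2 anomers, which converge in step 8.

Step 1
Reactants: 1 (R)-citramalic acid [(2R)-2-hydroxy-2-methylbutanedioic acid]
Product: 2 [(4R)-2,2,4-trimethyl-5-oxo-1,3-dioxolan-4-yl]acetic acid
Conditions: 2,2-dimethoxypropane, p-TsOH (cat.), acetone, rt
Reagents that add atoms: 2,2-dimethoxypropane, COC(C)(C)OC
Why: Acid-catalysed transacetalisation should tie the tertiary hydroxyl and the adjacent carboxyl into the five-membered dioxolanone (favoured over the six-membered alternative), leaving only the CH2CO2H group free and carrying the future C3 stereocentre unchanged from the chiral pool.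

Step 2
Reactants: 2 [(4R)-2,2,4-trimethyl-5-oxo-1,3-dioxolan-4-yl]acetic acid
Product: 4 (5R)-2,2,5-trimethyl-5-(4-methyl-2-oxopent-3-en-1-yl)-1,3-dioxolan-4-one, via acid chloride 3 (not isolated)
Conditions: (COCl)2, DMF (cat.), CH2Cl2, 0 °C to rt, evaporate; then 2-methylprop-1-enylmagnesium bromide premixed with ZnCl2, Pd(PPh3)4 (3 mol%), THF, 0 °C to rt
Reagents that add atoms: oxalyl chloride, O=C(Cl)C(=O)Cl (chlorine of 3 only); 2-methylprop-1-enylmagnesium bromide, CC(C)=C[Mg]Br
Why: Negishi acylation, in which the weakly basic alkenylzinc chloride should couple with the acid chloride under palladium catalysis without attacking the dioxolanone or causing β-elimination of the β-oxygen.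

Step 3
Reactants: 4 (5R)-2,2,5-trimethyl-5-(4-methyl-2-oxopent-3-en-1-yl)-1,3-dioxolan-4-one
Product: 5 (5R)-5-[(2R)-2-hydroxy-4-methylpent-3-en-1-yl]-2,2,5-trimethyl-1,3-dioxolan-4-one
Conditions: (S)-Me-CBS oxazaborolidine (0.2 equiv), catecholborane, toluene, −78 °C; pH 7 buffer work-up
Reagents that add atoms: none
Why: CBS reduction with the alkenyl group as the large and the CH2 group as the small substituent should give 1,2-reduction to the (R)-allylic alcohol under catalyst control, which sets the future C5.

Step 4
Reactants: 5 (5R)-5-[(2R)-2-hydroxy-4-methylpent-3-en-1-yl]-2,2,5-trimethyl-1,3-dioxolan-4-one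
Product: 6 (5R)-2,2,5-trimethyl-5-{(2R)-4-methyl-2-[(triethylsilyl)oxy]pent-3-en-1-yl}-1,3-dioxolan-4-one
Conditions: TESCl, imidazole, CH2Cl2, 0 °C
Reagents that add atoms: chlorotriethylsilane, CC[Si](Cl)(CC)CC
Why: Silylation of the secondary allylic alcohol should stop the γ-hydroxyl from translactonising onto the dioxolanone and installs a group that fluoride removes later without acid.

Step 5
Reactants: 6 (5R)-2,2,5-trimethyl-5-{(2R)-4-methyl-2-[(triethylsilyl)oxy]pent-3-en-1-yl}-1,3-dioxolan-4-one
Product: 7 S-ethyl (2R,4R)-2-hydroxy-2,6-dimethyl-4-[(triethylsilyl)oxy]hept-5-enethioate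
Conditions: AlMe3, EtSH, CH2Cl2, 0 °C to rt; Rochelle salt work-up
Reagents that add atoms: ethanethiol, CCS
Why: Aluminium thiolate ester-to-thioester exchange should open the activated dioxolanone at its carbonyl with loss of acetone, giving the thioester with a free tertiary hydroxyl and both stereocentres untouched.

Step 6
Reactants: 8 isofraxidin (7-hydroxy-6,8-dimethoxy-2H-chromen-2-one)
Product: 9 6,8-dimethoxy-7-[(tributylstannyl)methoxy]-2H-chromen-2-one
Conditions: K2CO3, DMF, 60 °C
Reagents that add atoms: tributyl(iodomethyl)stannane, CCCC[Sn](CCCC)(CCCC)CI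
Why: Williamson O-alkylation of the phenoxide with the SN2-reactive α-stannyl iodide should proceed under carbonate conditions that leave the coumarin lactone closed.

Step 7
Reactants: 7 S-ethyl (2R,4R)-2-hydroxy-2,6-dimethyl-4-[(triethylsilyl)oxy]hept-5-enethioate; 9 6,8-dimethoxy-7-[(tributylstannyl)methoxy]-2H-chromen-2-one
Product: 11 7-{[(3R,5R)-2,3-dihydroxy-3-methyl-5-(2-methylprop-1-en-1-yl)oxolan-2-yl]methoxy}-6,8-dimethoxy-2H-chromen-2-one (mixture of C2 anomers), via open-chain ketone 10 (not isolated)
Conditions: Pd2(dba)3 (2.5 mol%), tri(2-furyl)phosphine (20 mol%), copper(I) diphenylphosphinate (1.5 equiv), THF, 50 °C; then HF·pyridine, pyridine, 0 °C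
Reagents that add atoms: none
Why: Liebeskind–Srogl ketone synthesis in its thiol ester–organostannane form: copper(I)-assisted oxidative addition of Pd(0) into the C(O)–S bond of 7, transfer of the α-oxygenated CH2 group from tin to the acyl–palladium species (expected to outpace butyl transfer because of the α-oxygen, with copper taking up the thiolate and the phosphinate taking up tin) and reductive elimination should give ketone 10. The closest known reaction type is the palladium-catalysed alkoxymethylation of acyl electrophiles with (alkoxymethyl)stannanes. HF·pyridine then removes the triethylsilyl group and the C5 hydroxyl adds to the C2 ketone in a 5-exo-trig hemiketalisation that closes the oxolane ring. The new centre C2 of 11 is deliberately left as an anomeric mixture because it is defined only in step 8, while quaternary C3 and C5 cannot epimerise under these neutral conditions. The step needs chemoselectivity for the thioester over the coumarin lactone and its enoate double bond, which the base-free conditions and the copper-specific activation of the C–S bond should secure, and it should tolerate the free tertiary hydroxyl.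

Step 8
Reactants: 11 7-{[(3R,5R)-2,3-dihydroxy-3-methyl-5-(2-methylprop-1-en-1-yl)oxolan-2-yl]methoxy}-6,8-dimethoxy-2H-chromen-2-one
Product: 12 7-{[(2S,3R,5R)-3-hydroxy-3-methyl-5-(2-methylprop-1-en-1-yl)oxolan-2-yl]methoxy}-6,8-dimethoxy-2H-chromen-2-one (CNP0086110.2)
Conditions: Et3SiH, BF3·OEt2, CH2Cl2/MeCN, −78 to −40 °C
Reagents that add atoms: none
Why: Lewis acid/silane reductive deoxygenation of the hemiketal (C-glycoside-type), in which the five-membered oxocarbenium ion should take up hydride by inside attack on the envelope that places the C3 hydroxyl and the C5 alkenyl group pseudoequatorial and the C3 methyl pseudoaxial, so that hydrogen enters cis to the C3 hydroxyl and the CH2OAr arm ends up trans to it and trans to the C5 substituent (2S).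

Compound list
1 | (R)-citramalic acid [(2R)-2-hydroxy-2-methylbutanedioic acid] | C[C@@](O)(CC(=O)O)C(=O)O | starting material
2 | [(4R)-2,2,4-trimethyl-5-oxo-1,3-dioxolan-4-yl]acetic acid | CC1(C)O[C@](C)(CC(=O)O)C(=O)O1 | intermediate
3 | [(4R)-2,2,4-trimethyl-5-oxo-1,3-dioxolan-4-yl]acetyl chloride | CC1(C)O[C@](C)(CC(=O)Cl)C(=O)O1 | intermediate (not isolated)
4 | (5R)-2,2,5-trimethyl-5-(4-methyl-2-oxopent-3-en-1-yl)-1,3-dioxolan-4-one | CC1(C)O[C@](C)(CC(=O)C=C(C)C)C(=O)O1 | intermediate
5 | (5R)-5-[(2R)-2-hydroxy-4-methylpent-3-en-1-yl]-2,2,5-trimethyl-1,3-dioxolan-4-one | CC1(C)O[C@](C)(C[C@@H](O)C=C(C)C)C(=O)O1 | intermediate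
6 | (5R)-2,2,5-trimethyl-5-{(2R)-4-methyl-2-[(triethylsilyl)oxy]pent-3-en-1-yl}-1,3-dioxolan-4-one | CC1(C)O[C@](C)(C[C@@H](O[Si](CC)(CC)CC)C=C(C)C)C(=O)O1 | intermediate
7 | S-ethyl (2R,4R)-2-hydroxy-2,6-dimethyl-4-[(triethylsilyl)oxy]hept-5-enethioate | CCSC(=O)[C@](C)(O)C[C@@H](O[Si](CC)(CC)CC)C=C(C)C | intermediate
8 | isofraxidin (7-hydroxy-6,8-dimethoxy-2H-chromen-2-one) | COc1cc2ccc(=O)oc2c(OC)c1O | starting material
9 | 6,8-dimethoxy-7-[(tributylstannyl)methoxy]-2H-chromen-2-one | COc1cc2ccc(=O)oc2c(OC)c1OC[Sn](CCCC)(CCCC)CCCC | intermediate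
10 | 7-({(3R,5R)-3-hydroxy-3,7-dimethyl-2-oxo-5-[(triethylsilyl)oxy]oct-6-en-1-yl}oxy)-6,8-dimethoxy-2H-chromen-2-one | COc1cc2ccc(=O)oc2c(OC)c1OCC(=O)[C@](C)(O)C[C@@H](O[Si](CC)(CC)CC)C=C(C)C | intermediate (not isolated)
11 | 7-{[(3R,5R)-2,3-dihydroxy-3-methyl-5-(2-methylprop-1-en-1-yl)oxolan-2-yl]methoxy}-6,8-dimethoxy-2H-chromen-2-one (C2 anomers) | COc1cc2ccc(=O)oc2c(OC)c1OCC1(O)O[C@@H](C=C(C)C)C[C@@]1(C)O | intermediate
12 | 7-{[(2S,3R,5R)-3-hydroxy-3-methyl-5-(2-methylprop-1-en-1-yl)oxolan-2-yl]methoxy}-6,8-dimethoxy-2H-chromen-2-one | COc1cc2ccc(=O)oc2c(OC)c1OC[C@@H]1O[C@@H](C=C(C)C)C[C@@]1(C)O | target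

Total step count: 8. Longest linear sequence: 7 steps (steps 1–5, 7 and 8, from (R)-citramalic acid).

Steps most likely to fail

Step 7. Transfer of the aryloxymethyl group from tin to the hindered α-quaternary acyl–palladium centre may be slower than butyl transfer, decarbonylation or protodestannylation. The union would then be made by a radical route that sets out from 6 and 8. Lithium hydroxide in aqueous THF would open the dioxolanone of 6 to (2R,4R)-2-hydroxy-2,6-dimethyl-4-[(triethylsilyl)oxy]hept-5-enoic acid F1. Compound 8 would be O-alkylated with potassium (bromomethyl)trifluoroborate (K2CO3, DMF) to potassium {[(6,8-dimethoxy-2-oxo-2H-chromen-7-yl)oxy]methyl}trifluoroborate F2. Nickel/photoredox acyl cross-coupling (NiCl2·dme, dtbbpy, iridium photocatalyst, dimethyl dicarbonate to activate F1 in the flask, blue light) would join the aryloxymethyl radical from F2 with the acyl–nickel species from F1. This comes back to the route at ketone 10, which is then treated with HF·pyridine to give 11.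

Step 8. The Lewis acid may ionise the allylic C5–O bond, or hydride may add to the wrong face of the oxocarbenium ion. C2 would then be set by reagent-controlled ketone reduction and the ring closed by SN2 displacement with no Lewis acid. This sets out from ketone 10, isolated before the HF stage of step 7. CBS reduction with borane and the catalyst enantiomer that furnishes the (2R)-alcohol (tertiary carbinol carbon as large group, CH2OAr as small group) would give 7-({(2R,3R,5R)-2,3-dihydroxy-3,7-dimethyl-5-[(triethylsilyl)oxy]oct-6-en-1-yl}oxy)-6,8-dimethoxy-2H-chromen-2-one F3. Mesylation of the secondary hydroxyl only (MsCl, Et3N, CH2Cl2, −20 °C) would give (2R,3R,5R)-1-[(6,8-dimethoxy-2-oxo-2H-chromen-7-yl)oxy]-3-hydroxy-3,7-dimethyl-5-[(triethylsilyl)oxy]oct-6-en-2-yl methanesulfonate F4. TBAF in THF would free the C5 alkoxide, which displaces the mesylate in a 5-exo-tet closure with inversion at C2. This comes back to the route at target 12.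

Step 3. The catalyst may discriminate poorly between the isobutenyl group and the neopentyl-type CH2 group, and the product may lactonise during work-up. Luche reduction of 4 (NaBH4, CeCl3, MeOH, −78 °C) would instead give 5 together with its carbinol epimer (5R)-5-[(2S)-2-hydroxy-4-methylpent-3-en-1-yl]-2,2,5-trimethyl-1,3-dioxolan-4-one F5. The two diastereomers would be separated by chromatography, and F5 would be re-oxidised with MnO2 to 4 and recycled. The fallback sets out from 4 and comes back to the route at 5.

Further compounds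
F1 | step 7 | (2R,4R)-2-hydroxy-2,6-dimethyl-4-[(triethylsilyl)oxy]hept-5-enoic acid | OC(=O)[C@](C)(O)C[C@@H](O[Si](CC)(CC)CC)C=C(C)C
F2 | step 7 | potassium {[(6,8-dimethoxy-2-oxo-2H-chromen-7-yl)oxy]methyl}trifluoroborate | COc1cc2ccc(=O)oc2c(OC)c1OC[B-](F)(F)F.[K+]
F3 | step 8 | 7-({(2R,3R,5R)-2,3-dihydroxy-3,7-dimethyl-5-[(triethylsilyl)oxy]oct-6-en-1-yl}oxy)-6,8-dimethoxy-2H-chromen-2-one | COc1cc2ccc(=O)oc2c(OC)c1OC[C@@H](O)[C@](C)(O)C[C@@H](O[Si](CC)(CC)CC)C=C(C)C
F4 | step 8 | (2R,3R,5R)-1-[(6,8-dimethoxy-2-oxo-2H-chromen-7-yl)oxy]-3-hydroxy-3,7-dimethyl-5-[(triethylsilyl)oxy]oct-6-en-2-yl methanesulfonate | COc1cc2ccc(=O)oc2c(OC)c1OC[C@@H](OS(C)(=O)=O)[C@](C)(O)C[C@@H](O[Si](CC)(CC)CC)C=C(C)C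
F5 | step 3 | (5R)-5-[(2S)-2-hydroxy-4-methylpent-3-en-1-yl]-2,2,5-trimethyl-1,3-dioxolan-4-one | CC1(C)O[C@](C)(C[C@H](O)C=C(C)C)C(=O)O1
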